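Compound numbers used throughout: 1 4-(benzyloxy)benzyl chloride; 2 diethyl [4-(benzyloxy)benzyl]phosphonate; 3 3-(benzyloxy)benzaldehyde; 4 potassium carbanion of 2; 5 (E)-3,4'-bis(benzyloxy)stilbene; 6 3,4'-bis(benzyloxy)bibenzyl; 7 lunularin; 8 linear ether dimer of 7; 9 the target.

## Analysis of the target

The target is a tetra-aryl macrocycle in which four benzene rings are joined by two CH2CH2 bridges and two diaryl ether oxygens. Counted along the shortest path (four atoms of ring A, O, three of ring B, a bridge, four of ring C, O, three of ring D, a bridge) the ring is 20-membered. Ring A is a phenol with its OH meta to the bridge carbon and an aryloxy group at C4, ortho to that OH and para to the bridge. Ring D is a phenol with its OH para to the bridge carbon and an aryloxy group at C3, ortho to that OH; ring B is a meta-phenylene and ring C a para-phenylene, and both carry only ether oxygen. There is no stereocentre, so no stereochemical relationship has to be set. The sensitive parts are the two 2-aryloxyphenols, which are more easily oxidised than a simple alkylphenol, and the four benzylic methylenes. The difficulty is that neither ether-bearing carbon (C4 of ring A, C3 of ring D) sits on a ring with an electron-withdrawing group, so SNAr is closed without auxiliary groups, and a large ring must be closed without forming regio-isomeric rings. The strategy rests on one feature: cut at the two ether C–O bonds, rings B–C and rings A–D are each the skeleton of 7. The B–C half gives both its oxygens to the ethers, and the A–D half keeps both hydroxyls, each ortho to the carbon that receives an ether oxygen (O of ring C on C3 of ring D, O of ring B on C4 of ring A).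

## Retrosynthetic reasoning

9 to 8. The first cut is the bond between the ring B oxygen and C4 of ring A. C4 is ortho to the ring A hydroxyl that survives in 9, so in the forward sense it carries spin in the ring A phenoxyl radical. Opening here unrolls the macrocycle into linear dimer 8 without touching a bridge. The forward reaction has to oxidise the two 3-alkylphenol rings of 8 and join oxygen to carbon within one molecule; it is unimolecular and wants dilution, and it must leave the ring D phenol alone.

8 to two molecules of 7. The second cut, between the ring C oxygen and C3 of ring D, divides 8 into two molecules of 7. This carbon is again ortho to a hydroxyl that stays, and the para carbon of that ring is occupied by the bridge, so a 4-alkylphenoxyl radical can react only through oxygen or an ortho carbon. The gain is that all four rings and both bridges come from one C14 diphenol, with nothing to protect or pre-halogenate in the last step. This bond is made first in the forward direction, because the 4-alkylphenolate is oxidised at a lower potential than the 3-alkylphenolate, and it is bimolecular, so it wants concentration. The two bonds therefore ask for opposite regimes, and a uniformly dilute electrolysis would starve the first. The step is planned as one pot in two stages: concentrated at low potential, then diluted at a higher potential, in an alkaline medium so that the anode stops at the phenoxyl radical. An oxidase pocket would dictate which oxygen meets which carbon; at an electrode only the biases of 7 itself operate, and that is the accepted risk of a four-step route.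

7 to 5. No skeletal bond is cut. The two phenols are written as benzyl ethers and the CH2CH2 bridge as an E-alkene. Benzyl is chosen because a single catalytic hydrogenation saturates the alkene (passing through 6) and frees both phenols, so no separate Lewis-acid dealkylation is needed.

5 to 2 and 3. The central C=C bond is cut. This divides the stilbene into two benzylic C7 pieces of equal size, each from a commercial benzyl ether. The forward Horner–Wadsworth–Emmons reaction has to add carbanion 4 to aldehyde 3 and eliminate; it gives the E-isomer, whose geometry is erased later but which is a single crystalline compound.

2 to 1. The C–P bond is cut. The forward Arbuzov reaction on a primary benzylic chloride is reliable and leaves the benzyl ether alone.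

## Alternatives that were turned down

Alternative 1: The ring C oxygen–ring D carbon bond is cut. Open-chain precursor A1 already carries the ring B–O–ring A ether, both bridges, ring A as its methyl ether, two bromines ortho to the ring D hydroxyl and two chlorines ortho to the ring C hydroxyl. Tl(NO3)3 (trivalent thallium) in methanol would oxidise the dibromophenol of ring D, the ring C phenol oxygen would add at a bromine-bearing ortho carbon, and reductive work-up with zinc in acetic acid would restore the aromatic ring with loss of that bromine, giving macrocycle A2.
- For it: the halogens block C–C coupling, decide which ring is oxidised and which gives its oxygen, and the ring closes in a unimolecular step. On selectivity of the ether-forming event this alternative is clearly stronger than the chosen step.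
- Against it: A1 is a long linear construct with four halogens placed regioselectively; a stoichiometric, highly toxic thallium salt is used late; A2 still needs removal of one bromine and two chlorines and a demethylation. The halogen device also does nothing for the ring A ether, which needs a second method.
- Comparison: the chosen route gives up this control and offers four steps in place of well over a dozen, with no halogen or protecting group to install and remove.

Alternative 2: The ring B oxygen–ring A carbon bond is cut with ring A at a lower oxidation level. In precursor A3, ring A is a 3-substituted cyclohex-2-enone with bromine at C6 (the alpha-prime carbon), and the ring B phenol is free. Cs2CO3 at high dilution would form the phenoxide, which displaces the bromide by SN2 to give macrocyclic 6-aryloxycyclohex-2-enone A4 (racemic; the centre disappears on aromatisation). Dehydrogenation of the enone ring of A4 and demethylation of ring D would follow.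
- For it: phenoxide O-alkylation is mild and metal-free, and the position of the bromide fixes the ether site on ring A beyond doubt. That is a stronger answer to the C4 against C2 or C6 question than anything in the chosen step.
- Against it: a secondary alpha-bromo ketone under basic phenoxide can lose HBr, and the ambident phenoxide can attack through carbon. The bromide must be introduced regioselectively in a long precursor, the enone must later be dehydrogenated beside three electron-rich rings, and the second ether and both bridges still come from other chemistry.
- Comparison: it is many steps longer and changes the oxidation level of ring A twice, whereas the chosen route keeps all four rings aromatic throughout.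

Alternative 3: The ring B carbon–oxygen bond is cut by way of a ring one atom larger. The 21-membered macrolactone A5, an aryl ester between a ring B carboxyl group and the ring A phenol, would lose CO. Ni(cod)2 (zerovalent nickel) with an electron-rich chelating bisphosphine and K3PO4 in hot toluene would insert into the acyl C–O bond, extrude CO and reductively eliminate the diaryl ether, giving A6, the di-O-methyl ether of the target. Demethylation would finish.
- For it: macrolactonisation is among the most dependable ring closures, and the uncertain step then happens inside a ring already made, with no dilution problem. On ring formation this alternative is stronger than the chosen step.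
- Against it: decarbonylative ether formation works best with electron-poor acyl partners. Here the acyl group is a plain meta-alkylbenzoyl and the leaving group an electron-rich ortho-methoxy phenoxide, a poor pairing for oxidative addition and for C–O reductive elimination from nickel. The temperatures needed invite ester exchange, and A5 itself needs a long linear assembly.
- Comparison: the chosen route is far shorter and needs no transition metal in its last step; it lacks the unambiguous ring formation that A5 would provide.

Key step: step 4

Remark on the chemistry: the target has no stereocentre, and its 20-membered ring is taken to be conformationally mobile at room temperature, so no element of planar chirality is controlled.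

## Route

Step 1
Reactants: 1 4-(benzyloxy)benzyl chloride
Product: 2 diethyl [4-(benzyloxy)benzyl]phosphonate
Conditions: P(OEt)3 (3 equiv, neat), 140 °C; excess P(OEt)3 distilled off
Reagents that add atoms: triethyl phosphite, CCOP(OCC)OCC
Why: Michaelis–Arbuzov reaction; the phosphite displaces the primary benzylic chloride and chloride then dealkylates the phosphonium intermediate, the volatile alkyl chloride leaving the melt; the benzyl ether is inert.

Step 2
Reactants: 2 diethyl [4-(benzyloxy)benzyl]phosphonate; 3 3-(benzyloxy)benzaldehyde
Product: 5 (E)-3,4'-bis(benzyloxy)stilbene, via potassium phosphonate carbanion 4 (not isolated)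
Conditions: KOtBu (1.2 equiv), THF, 0 °C; then 3, 0 °C to rt
Reagents that add atoms: none
Why: Horner–Wadsworth–Emmons olefination; carbanion 4 adds to the non-enolisable aldehyde and the adduct eliminates phosphate to the E-alkene. The geometry is of no consequence because the double bond is hydrogenated in step 3.

Step 3
Reactants: 5 (E)-3,4'-bis(benzyloxy)stilbene
Product: 7 lunularin, via 3,4'-bis(benzyloxy)bibenzyl 6 (not isolated)
Conditions: H2 (1 atm), 10% Pd/C, EtOAc–EtOH 1:1, rt
Reagents that add atoms: none
Why: Catalytic hydrogenation saturates the stilbene double bond first, and hydrogenolysis of the two aryl benzyl ethers follows on the same catalyst; no other reducible group is present.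

Step 4
Reactants: 7 lunularin (two molecules)
Product: 9 target macrocycle, via linear ether dimer 8 (not isolated)
Conditions: controlled-potential anodic oxidation under N2, undivided cell, reticulated vitreous carbon anode, Pt cathode, K2CO3 (0.1 M), MeOH–H2O 1:1, rt; stage one: 7 at 20 mM, anode at the foot of the first phenolate wave (fixed by cyclic voltammetry, expected near +0.4 V vs Ag/AgCl), to partial conversion; stage two: diluted to about 1 mM, potential raised by about 0.15 V; then AcOH, EtOAc extraction, preparative HPLC
Reagents that add atoms: none
Why: Proposed new method: in the carbonate medium the phenols are ionised, and an anode held at the foot of the phenolate wave takes one electron from a phenolate without reaching the phenoxonium stage, so the chemistry is that of phenoxyl radicals; the 4-alkylphenolate is the easier one to oxidise, its radical carries spin on oxygen and on the two ortho carbons only (the para carbon holds the bridge), and recombination of the oxygen of one such radical with an ortho carbon of another, followed by enolisation of the 6-aryloxycyclohexa-2,4-dienone, gives linear dimer 8 with rings C and D joined. After dilution and at the higher potential the 3-alkylphenolates of rings A and B are oxidised as well, the ring B oxygen recombines with C4 of ring A (ortho to its oxygen, para to its bridge), and enolisation gives 9. The closest known reaction type is the one-electron oxidative coupling of para-alkylphenols, chemical or anodic, in which the ortho-aryloxyphenol appears beside the C–C dimers, together with the anodic growth of oxyphenylene chains from phenolates; a twofold, ring-closing version on an unprotected dihydroxybibenzyl has not been shown. The 20-membered ring is closed end to end by intramolecular radical recombination within a doubly oxidised molecule of 8, and it competes with chain growth only because stage two is dilute; no stereocentre is formed. The step needs O–C in place of C–C coupling, the pairing of para ring with para ring and of meta ring with meta ring, ring B as oxygen donor and ring A as carbon acceptor, attack at C4 of ring A and not at C2 or C6, and a ring D phenol that stays out of the second coupling. The substrate secures the first pairing through the lower oxidation potential of its 4-alkylphenolate and the blocked para carbons of rings C and D, and it makes the two hydroxyls that survive the activators of the two carbons that are oxygenated. The other requirements are not secured by the substrate, so 9 should be expected as one component of a dimer mixture, from which it is separated.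

## Compound list

1 | 4-(benzyloxy)benzyl chloride [1-(benzyloxy)-4-(chloromethyl)benzene] | ClCc1ccc(OCc2ccccc2)cc1 | starting material
2 | diethyl [4-(benzyloxy)benzyl]phosphonate | CCOP(=O)(OCC)Cc1ccc(OCc2ccccc2)cc1 | intermediate
3 | 3-(benzyloxy)benzaldehyde | O=Cc1cccc(OCc2ccccc2)c1 | starting material
4 | potassium [4-(benzyloxy)phenyl](diethoxyphosphoryl)methanide | CCOP(=O)(OCC)[CH-]c1ccc(OCc2ccccc2)cc1.[K+] | intermediate (not isolated)
5 | (E)-3,4'-bis(benzyloxy)stilbene [1-(benzyloxy)-3-{(E)-2-[4-(benzyloxy)phenyl]ethenyl}benzene] | c1ccc(cc1)COc1cccc(/C=C/c2ccc(OCc3ccccc3)cc2)c1 | intermediate
6 | 3,4'-bis(benzyloxy)bibenzyl [1-(benzyloxy)-3-{2-[4-(benzyloxy)phenyl]ethyl}benzene] | c1ccc(cc1)COc1cccc(CCc2ccc(OCc3ccccc3)cc2)c1 | intermediate (not isolated)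
7 | lunularin [3-[2-(4-hydroxyphenyl)ethyl]phenol] | Oc1ccc(CCc2cccc(O)c2)cc1 | intermediate
8 | linear ether dimer, 2-{4-[2-(3-hydroxyphenyl)ethyl]phenoxy}-4-[2-(3-hydroxyphenyl)ethyl]phenol | Oc1cccc(CCc2ccc(Oc3cc(CCc4cccc(O)c4)ccc3O)cc2)c1 | intermediate (not isolated)
9 | target macrocycle (20-membered cyclic bis-ether of two lunularin units; OH of ring A and of ring D each ortho to an ether oxygen) | Oc1cc2ccc1Oc1cccc(c1)CCc1ccc(cc1)Oc1cc(ccc1O)CC2 | target

## Step count and least certain steps

Total step count: 4. Longest linear sequence: 4 steps (1 to 9).

**Step 4 (key step).** What is most likely to go wrong is loss of selectivity in the recombination of the phenoxyl radicals, through processes that the substrate does not block: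
- (a) C–C coupling at the ortho carbons of the para rings, and ortho–para coupling at the bridge-bearing carbon, which usually outrun O–C coupling when para-alkylphenols are oxidised.
- (b) In stage two, further oxidation of the ring D phenol of 8, which as a 2-aryloxyphenol is the most easily oxidised site, leading to chain growth in place of ring closure.
- (c) Unimolecular C–C spiro-coupling between the two rings of one bibenzyl unit once both are oxidised, a five-membered closure that is entropically far ahead of a 20-membered one.
- (d) Closure with the roles of rings A and B exchanged, or at C2 or C6 of ring A.
- (e) Passivation of the anode by oxyphenylene films.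

Control of this kind would come from an oxidase pocket, which is not at hand.

The fallback uses known chemistry only; it sets out from phosphonate 2 and comes back to the route at 9. Olefination of 2 with 3-hydroxybenzaldehyde (two equivalents of KOtBu, THF) would give (E)-3-{2-[4-(benzyloxy)phenyl]ethenyl}phenol F1, in which only the ring B oxygen is free. SNAr with 4-fluoro-3-methoxybenzaldehyde (K2CO3, DMF, 120 °C) would place ring A on that oxygen, para to the formyl group, giving 4-(3-{(E)-2-[4-(benzyloxy)phenyl]ethenyl}phenoxy)-3-methoxybenzaldehyde F2. An Arbuzov reaction of 3-bromo-4-methoxybenzyl bromide with triethyl phosphite would give diethyl (3-bromo-4-methoxybenzyl)phosphonate F3. A second Horner–Wadsworth–Emmons reaction of F3 with F2 would give the bis-stilbene 1-(benzyloxy)-4-[(E)-2-(3-{4-[(E)-2-(3-bromo-4-methoxyphenyl)ethenyl]-2-methoxyphenoxy}phenyl)ethenyl]benzene F4. Diimide (TsNHNH2, NaOAc, aqueous DME, reflux) would saturate both alkenes without touching the aryl bromide or the benzyl ether, giving 1-(benzyloxy)-4-[2-(3-{4-[2-(3-bromo-4-methoxyphenyl)ethyl]-2-methoxyphenoxy}phenyl)ethyl]benzene F5. BCl3 with pentamethylbenzene in CH2Cl2 at −78 °C would free the ring C phenol, giving 4-[2-(3-{4-[2-(3-bromo-4-methoxyphenyl)ethyl]-2-methoxyphenoxy}phenyl)ethyl]phenol F6. An intramolecular Ullmann ether synthesis (CuCl, 2,2,6,6-tetramethylheptane-3,5-dione, Cs2CO3, NMP, 120 °C, slow addition) would close the 20-membered ring at the bromine-bearing carbon of ring D, giving the di-O-methyl ether of the target F7. BBr3 in CH2Cl2 would cleave the two methyl ethers to give 9. Every ether site and the pairing of the rings are fixed here by the building blocks, at the price of seven steps from 2 in the longest line.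

**Step 3.** What may go wrong is incomplete hydrogenolysis. The alkene is saturated quickly, but cleavage of the two aryl benzyl ethers can stall if the palladium surface is poisoned by traces of phosphorus species carried over from step 2, leaving partly debenzylated material. The fallback sets out from stilbene 5 and comes back at 7. Diimide (TsNHNH2, NaOAc, aqueous DME, reflux) would reduce the alkene alone to give 6, now isolated, and BCl3 with pentamethylbenzene in CH2Cl2 at −78 °C would cleave both benzyl ethers without any metal catalyst to give 7. No new compound is made.

**Step 2.** What may go wrong is incomplete olefination. The para-benzyloxy group destabilises carbanion 4, so deprotonation of 2 by KOtBu is an unfavourable equilibrium, and aldehyde 3 may be consumed by alkoxide-induced disproportionation before it is olefinated. The fallback sets out from aldehyde 3 and comes back at stilbene 5. Wittig methylenation of 3 (Ph3PCH3Br, KOtBu, THF) would give 1-(benzyloxy)-3-ethenylbenzene F8, and a Mizoroki–Heck reaction of F8 with 1-(benzyloxy)-4-iodobenzene (Pd(OAc)2, P(o-tol)3, Et3N, DMF, 100 °C) would give 5 as the E-isomer.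

## Further compounds

F1 | step 4 | (E)-3-{2-[4-(benzyloxy)phenyl]ethenyl}phenol | Oc1cccc(/C=C/c2ccc(OCc3ccccc3)cc2)c1
F2 | step 4 | 4-(3-{(E)-2-[4-(benzyloxy)phenyl]ethenyl}phenoxy)-3-methoxybenzaldehyde | COc1cc(C=O)ccc1Oc1cccc(/C=C/c2ccc(OCc3ccccc3)cc2)c1
F3 | step 4 | diethyl (3-bromo-4-methoxybenzyl)phosphonate | CCOP(=O)(OCC)Cc1ccc(OC)c(Br)c1
F4 | step 4 | 1-(benzyloxy)-4-[(E)-2-(3-{4-[(E)-2-(3-bromo-4-methoxyphenyl)ethenyl]-2-methoxyphenoxy}phenyl)ethenyl]benzene | COc1ccc(/C=C/c2ccc(Oc3cccc(/C=C/c4ccc(OCc5ccccc5)cc4)c3)c(OC)c2)cc1Br
F5 | step 4 | 1-(benzyloxy)-4-[2-(3-{4-[2-(3-bromo-4-methoxyphenyl)ethyl]-2-methoxyphenoxy}phenyl)ethyl]benzene | COc1ccc(CCc2ccc(Oc3cccc(CCc4ccc(OCc5ccccc5)cc4)c3)c(OC)c2)cc1Br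
F6 | step 4 | 4-[2-(3-{4-[2-(3-bromo-4-methoxyphenyl)ethyl]-2-methoxyphenoxy}phenyl)ethyl]phenol | COc1ccc(CCc2ccc(Oc3cccc(CCc4ccc(O)cc4)c3)c(OC)c2)cc1Br
F7 | step 4 | di-O-methyl ether of the target (rings A and D as methyl ethers) | COc1cc2ccc1Oc1cccc(c1)CCc1ccc(cc1)Oc1cc(ccc1OC)CC2
F8 | step 2 | 1-(benzyloxy)-3-ethenylbenzene | C=Cc1cccc(OCc2ccccc2)c1
F0 | step 3 | none | none
A1 | alternative 1 | open-chain precursor, 2,6-dibromo-4-(2-{4-[3-(2-(3,5-dichloro-4-hydroxyphenyl)ethyl)phenoxy]-3-methoxyphenyl}ethyl)phenol | Oc1c(Br)cc(CCc2ccc(Oc3cccc(CCc4cc(Cl)c(O)c(Cl)c4)c3)c(OC)c2)cc1Br
A2 | alternative 1 | halogenated macrocycle (ring D bromophenol, ring C dichloro, ring A methyl ether) | Oc1c(Br)cc2cc1Oc1c(Cl)cc(cc1Cl)CCc1cccc(c1)Oc1ccc(CC2)cc1OC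
A3 | alternative 2 | 6-bromo-3-[2-(4-methoxy-3-{4-[2-(3-hydroxyphenyl)ethyl]phenoxy}phenyl)ethyl]cyclohex-2-en-1-one (racemic) | O=C1C=C(CCc2ccc(OC)c(Oc3ccc(CCc4cccc(O)c4)cc3)c2)CCC1Br
A4 | alternative 2 | macrocyclic 6-aryloxycyclohex-2-enone (racemic, one enantiomer drawn) | O=C1C=C2CC[C@@H]1Oc1cccc(c1)CCc1ccc(cc1)Oc1cc(ccc1OC)CC2
A5 | alternative 3 | 21-membered macrolactone (ring B carboxyl esterified with the ring A phenol, rings A and D as methyl ethers) | COc1ccc2cc1Oc1ccc(cc1)CCc1cccc(c1)C(=O)Oc1ccc(CC2)cc1OC
A6 | alternative 3 | di-O-methyl ether of the target | COc1ccc2cc1Oc1ccc(cc1)CCc1cccc(c1)Oc1ccc(CC2)cc1OC
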